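The route rests on cutting ring A at C4–C5 and C6–C1: C1–C4 come from a 3-acetyl-4-methoxy-2-pyrone, C5–C6 from the ethynyl ether of the ring B phenol. Ring A bears oxygen at C3, C4 and C5 with only O5 arylated, hydrogen at C2 and C6 and the ring D bridge at C1, exactly the pattern an acylpyrone and a terminal aryloxyalkyne deliver. One inverse-demand Diels–Alder reaction with CO2 loss closes ring A, sets the A–O–B ether and unites both halves; the acetyl group later becomes O4. The precursor is the pyrone carrying, at C6, the CH2CH2–ring D–O–ring C unit with a masked aldehyde.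

Key step: step 11

Remark on the chemistry: the target has no stereocentre; the macrocyclic stilbene 25 is drawn as the Z isomer, and either alkene geometry is expected to converge on 26 in step 16.

Step 1
Reactants: 1 2-hydroxy-3,4-dimethoxybenzaldehyde
Product: 2 6-(1,3-dioxolan-2-yl)-2,3-dimethoxyphenol
Conditions: HOCH2CH2OH (5 equiv), p-TsOH·H2O (cat.), PhMe, reflux, Dean–Stark; Et3N quench
Reagents that add atoms: ethylene glycol, OCCO
Why: Acid-catalysed acetalisation driven by azeotropic removal of water masks the ring C aldehyde for the later hydride, carbanion and peracid steps and leaves the phenol free.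

Step 2
Reactants: 2 6-(1,3-dioxolan-2-yl)-2,3-dimethoxyphenol; 3 2-fluorobenzaldehyde
Product: 4 2-[6-(1,3-dioxolan-2-yl)-2,3-dimethoxyphenoxy]benzaldehyde
Conditions: K2CO3, DMF, 120 °C
Reagents that add atoms: none
Why: Nucleophilic aromatic substitution, in which the phenoxide displaces the fluoride activated by the ortho formyl group through a Meisenheimer adduct, should form the C–O–D diaryl ether while the base-stable acetal is untouched.

Step 3
Reactants: 4 2-[6-(1,3-dioxolan-2-yl)-2,3-dimethoxyphenoxy]benzaldehyde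
Product: 5 {2-[6-(1,3-dioxolan-2-yl)-2,3-dimethoxyphenoxy]phenyl}methanol
Conditions: NaBH4, MeOH–THF, 0 °C
Reagents that add atoms: none
Why: Borohydride reduction of the only free aldehyde gives the ring D benzylic alcohol; the acetal and the ethers are inert to hydride.

Step 4
Reactants: 5 {2-[6-(1,3-dioxolan-2-yl)-2,3-dimethoxyphenoxy]phenyl}methanol
Product: 6 2-{2-[2-(bromomethyl)phenoxy]-3,4-dimethoxyphenyl}-1,3-dioxolane
Conditions: CBr4, PPh3, 2,6-lutidine, CH2Cl2, 0 °C
Reagents that add atoms: carbon tetrabromide, BrC(Br)(Br)Br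
Why: The Appel reaction turns the primary benzylic alcohol into the bromide under essentially neutral, buffered conditions that an aryl dioxolane tolerates.

Step 5
Reactants: 6 2-{2-[2-(bromomethyl)phenoxy]-3,4-dimethoxyphenyl}-1,3-dioxolane; 7 4-hydroxy-6-methyl-2H-pyran-2-one (triacetic acid lactone)
Product: 9 6-(2-{2-[6-(1,3-dioxolan-2-yl)-2,3-dimethoxyphenoxy]phenyl}ethyl)-4-hydroxy-2H-pyran-2-one, via triacetic acid lactone dilithium dianion 8 (not isolated)
Conditions: 7 (1.5 equiv), LiN(i-Pr)2 (3.0 equiv, commercial solution), THF–DMPU, −78 → −40 °C; then 6, −78 → 0 °C; AcOH quench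
Reagents that add atoms: none
Why: The dianion reacts in an SN2 alkylation at its last-formed and most basic site, the 6-methyl carbanion, so the benzylic bromide installs the CH2CH2 bridge while the O4 anion stays protected as its lithium salt.

Step 6
Reactants: 9 6-(2-{2-[6-(1,3-dioxolan-2-yl)-2,3-dimethoxyphenoxy]phenyl}ethyl)-4-hydroxy-2H-pyran-2-one
Product: 11 3-acetyl-6-(2-{2-[6-(1,3-dioxolan-2-yl)-2,3-dimethoxyphenoxy]phenyl}ethyl)-4-hydroxy-2H-pyran-2-one, via pyranone 4-O-acetate 10 (not isolated)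
Conditions: AcOH (1.1 equiv), DCC, DMAP, PhMe, rt then 60 °C
Reagents that add atoms: acetic acid, CC(=O)O
Why: Steglich O-acetylation of the 4-hydroxypyrone is followed by a DMAP-mediated Fries-type O-to-C acyl shift to C3, the standard entry to 3-acyl-4-hydroxy-2-pyrones, with the hydrogen-bonded product as the thermodynamic sink.

Step 7
Reactants: 11 3-acetyl-6-(2-{2-[6-(1,3-dioxolan-2-yl)-2,3-dimethoxyphenoxy]phenyl}ethyl)-4-hydroxy-2H-pyran-2-one
Product: 12 3-acetyl-6-(2-{2-[6-(1,3-dioxolan-2-yl)-2,3-dimethoxyphenoxy]phenyl}ethyl)-4-methoxy-2H-pyran-2-one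
Conditions: Me2SO4, K2CO3, acetone, reflux
Reagents that add atoms: dimethyl sulfate, COS(=O)(=O)OC
Why: Williamson-type O-methylation of the acidic vinylogous acid at O4 with a hard methylating agent should give the 4-methoxy-2-pyrone, which removes the acidic proton that would otherwise destroy the ynol ether in step 11.

Step 8
Reactants: 13 4-hydroxybenzaldehyde
Product: 14 4-(1,3-dioxolan-2-yl)phenol
Conditions: HOCH2CH2OH (5 equiv), p-TsOH·H2O (cat.), PhMe, reflux, Dean–Stark; Et3N quench
Reagents that add atoms: ethylene glycol, OCCO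
Why: Acid-catalysed acetalisation with water removal masks the ring B aldehyde against butyllithium and peracid and keeps the later ynol ether electron-rich.

Step 9
Reactants: 14 4-(1,3-dioxolan-2-yl)phenol
Product: 15 2-{4-[(E)-1,2-dichloroethenyloxy]phenyl}-1,3-dioxolane
Conditions: Cl2C=CHCl (1.5 equiv), K2CO3, DMF, 70 °C
Reagents that add atoms: trichloroethylene, ClC=C(Cl)Cl
Why: Base-induced loss of HCl from trichloroethylene gives dichloroacetylene, to which the phenoxide adds with anti protonation, a known nucleophilic addition to a haloalkyne that gives the E dichlorovinyl ether.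

Step 10
Reactants: 15 2-{4-[(E)-1,2-dichloroethenyloxy]phenyl}-1,3-dioxolane
Product: 18 2-(4-ethynyloxyphenyl)-1,3-dioxolane, via chloroalkyne 16 (not isolated), via lithium acetylide 17 (not isolated)
Conditions: n-BuLi (2.2 equiv), Et2O, −78 → −40 °C; H2O quench at −78 °C; short cold silica filtration, kept as a cold PhMe solution
Reagents that add atoms: none
Why: Vinylic deprotonation and beta-elimination of chloride give the chloroalkyne, lithium–chlorine exchange gives the lithium aryloxyacetylide, and protonation gives the terminal ynol ether, the established dichlorovinyl ether route to aryloxyacetylenes.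

Step 11
Reactants: 12 3-acetyl-6-(2-{2-[6-(1,3-dioxolan-2-yl)-2,3-dimethoxyphenoxy]phenyl}ethyl)-4-methoxy-2H-pyran-2-one; 18 2-(4-ethynyloxyphenyl)-1,3-dioxolane
Product: 20 1-[2-[4-(1,3-dioxolan-2-yl)phenoxy]-4-(2-{2-[6-(1,3-dioxolan-2-yl)-2,3-dimethoxyphenoxy]phenyl}ethyl)-6-methoxyphenyl]ethanone, via bicyclic lactone 19 (not isolated)
Conditions: 18 (3 equiv, added in three portions), 2,6-di-tert-butyl-4-methylphenol (trace), PhMe, 110 °C, sealed tube
Reagents that add atoms: none
Why: The electron-rich ynol ether 18 and the acetyl-activated pyrone 12 should combine in an asynchronous [4+2] cycloaddition across pyrone C3 and C6 to the 2-oxabicyclo[2.2.2]octadienone 19, which loses CO2 by a retro-[4+2] step at this temperature and so gives the benzene ring directly, with no oxidation needed. The closest known reaction type is the inverse-demand Diels–Alder reaction with decarboxylation of 3-acyl- and 3-alkoxycarbonyl-2-pyrones with ynamines, alkoxyalkynes and ketene acetals. Ring A is closed as a six-membered carbocycle by intermolecular [4+2] annulation, the alkyne CH bonding to pyrone C6 (ring A C6–C1) and the oxygen-bearing alkyne carbon to pyrone C3 (ring A C4–C5). No stereocentre remains, because the two racemic bridgehead centres of 19 are erased when CO2 leaves. The only selectivity required is this orientation, which the polarisation of both partners secures: the nucleophilic terminal carbon of 18 attacks C6, the acceptor terminus conjugated with both carbonyl groups, while the developing oxocarbenium carbon closes onto the doubly stabilised C3. Because the C4 methoxy donor makes the diene less reactive than the parent acylpyrones, 18 is used in excess and fed in portions so that cycloaddition can compete with its thermal oligomerisation.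

Step 12
Reactants: 20 1-[2-[4-(1,3-dioxolan-2-yl)phenoxy]-4-(2-{2-[6-(1,3-dioxolan-2-yl)-2,3-dimethoxyphenoxy]phenyl}ethyl)-6-methoxyphenyl]ethanone
Product: 21 2-[4-(1,3-dioxolan-2-yl)phenoxy]-4-(2-{2-[6-(1,3-dioxolan-2-yl)-2,3-dimethoxyphenoxy]phenyl}ethyl)-6-methoxyphenyl acetate
Conditions: mCPBA, Na2HPO4, CH2Cl2, 0 °C → rt
Reagents that add atoms: 3-chloroperoxybenzoic acid, OOC(=O)c1cccc(Cl)c1
Why: In this Baeyer–Villiger oxidation the electron-rich, doubly ortho-oxygenated ring A carbon migrates in preference to methyl, which places oxygen on C4, and the phosphate buffer keeps both dioxolanes intact.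

Step 13
Reactants: 21 2-[4-(1,3-dioxolan-2-yl)phenoxy]-4-(2-{2-[6-(1,3-dioxolan-2-yl)-2,3-dimethoxyphenoxy]phenyl}ethyl)-6-methoxyphenyl acetate
Product: 23 2-{4-[5-(2-{2-[6-(1,3-dioxolan-2-yl)-2,3-dimethoxyphenoxy]phenyl}ethyl)-2,3-dimethoxyphenoxy]phenyl}-1,3-dioxolane, via ring A phenol 22 (not isolated)
Conditions: K2CO3, MeOH–DMF, rt; then MeI, 40 °C
Reagents that add atoms: iodomethane, CI
Why: Base-catalysed methanolysis of the aryl acetate frees the C4 phenoxide, which is methylated in the same flask by a Williamson ether synthesis so that no free phenol enters the low-valent titanium step.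

Step 14
Reactants: 23 2-{4-[5-(2-{2-[6-(1,3-dioxolan-2-yl)-2,3-dimethoxyphenoxy]phenyl}ethyl)-2,3-dimethoxyphenoxy]phenyl}-1,3-dioxolane
Product: 24 2-(2-{2-[3-(4-formylphenoxy)-4,5-dimethoxyphenyl]ethyl}phenoxy)-3,4-dimethoxybenzaldehyde
Conditions: 2 M HCl, THF, rt
Reagents that add atoms: water, O
Why: Acid-catalysed acetal hydrolysis releases both aryl aldehydes at once, and the methyl and diaryl ethers are inert to dilute acid.

Step 15
Reactants: 24 2-(2-{2-[3-(4-formylphenoxy)-4,5-dimethoxyphenyl]ethyl}phenoxy)-3,4-dimethoxybenzaldehyde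
Product: 25 tetra-O-methyl macrocyclic stilbene (17-membered ring, Z alkene between ring B and ring C)
Conditions: TiCl4, Zn, pyridine, THF, reflux; dialdehyde added by syringe pump over 20 h (final 2 mM)
Reagents that add atoms: none
Why: In the intramolecular McMurry coupling, low-valent titanium pinacol-couples the two aryl aldehydes and deoxygenates the titanium diolate to the alkene, and slow addition at high dilution favours the 17-membered ring, a closure type established for macrocyclic bis(bibenzyl)s.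

Step 16
Reactants: 25 tetra-O-methyl macrocyclic stilbene
Product: 26 tetra-O-methyl ether of the target (saturated macrocycle)
Conditions: H2 (1 atm), Pd/C (10% Pd on carbon), EtOAc, rt
Reagents that add atoms: none
Why: Heterogeneous catalytic hydrogenation saturates the stilbene double bond of either geometry, and aryl methyl and diaryl ethers are not hydrogenolysed under these conditions.

Step 17
Reactants: 26 tetra-O-methyl ether of the target
Product: 27 CNP0114693.0 (target)
Conditions: BBr3 (10 equiv), CH2Cl2, −78 °C → rt; then H2O, 0 °C, under N2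
Reagents that add atoms: none
Why: In this BBr3 demethylation, bromide attacks the methyl carbon of each of the four borane-complexed aryl methyl ethers, whereas the two diaryl ether bonds offer no carbon open to SN2 attack and survive.

Compound list
1 | 2-hydroxy-3,4-dimethoxybenzaldehyde | O=Cc1ccc(OC)c(OC)c1O | starting material
2 | 6-(1,3-dioxolan-2-yl)-2,3-dimethoxyphenol | Oc1c(C2OCCO2)ccc(OC)c1OC | intermediate
3 | 2-fluorobenzaldehyde | O=Cc1ccccc1F | starting material
4 | 2-[6-(1,3-dioxolan-2-yl)-2,3-dimethoxyphenoxy]benzaldehyde | O=Cc1ccccc1Oc1c(C2OCCO2)ccc(OC)c1OC | intermediate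
5 | {2-[6-(1,3-dioxolan-2-yl)-2,3-dimethoxyphenoxy]phenyl}methanol | OCc1ccccc1Oc1c(C2OCCO2)ccc(OC)c1OC | intermediate
6 | 2-{2-[2-(bromomethyl)phenoxy]-3,4-dimethoxyphenyl}-1,3-dioxolane | BrCc1ccccc1Oc1c(C2OCCO2)ccc(OC)c1OC | intermediate
7 | 4-hydroxy-6-methyl-2H-pyran-2-one (triacetic acid lactone) | CC1=CC(O)=CC(=O)O1 | starting material
8 | dilithium dianion of triacetic acid lactone (O4 and 6-methyl carbon) | [Li+].[Li+].[CH2-]C1=CC([O-])=CC(=O)O1 | intermediate
9 | 6-(2-{2-[6-(1,3-dioxolan-2-yl)-2,3-dimethoxyphenoxy]phenyl}ethyl)-4-hydroxy-2H-pyran-2-one | OC1=CC(=O)OC(CCc2ccccc2Oc2c(C3OCCO3)ccc(OC)c2OC)=C1 | intermediate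
10 | 6-(2-{2-[6-(1,3-dioxolan-2-yl)-2,3-dimethoxyphenoxy]phenyl}ethyl)-2-oxo-2H-pyran-4-yl acetate | CC(=O)OC1=CC(=O)OC(CCc2ccccc2Oc2c(C3OCCO3)ccc(OC)c2OC)=C1 | intermediate
11 | 3-acetyl-6-(2-{2-[6-(1,3-dioxolan-2-yl)-2,3-dimethoxyphenoxy]phenyl}ethyl)-4-hydroxy-2H-pyran-2-one | CC(=O)C1=C(O)C=C(CCc2ccccc2Oc2c(C3OCCO3)ccc(OC)c2OC)OC1=O | intermediate
12 | 3-acetyl-6-(2-{2-[6-(1,3-dioxolan-2-yl)-2,3-dimethoxyphenoxy]phenyl}ethyl)-4-methoxy-2H-pyran-2-one | CC(=O)C1=C(OC)C=C(CCc2ccccc2Oc2c(C3OCCO3)ccc(OC)c2OC)OC1=O | intermediate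
13 | 4-hydroxybenzaldehyde | O=Cc1ccc(O)cc1 | starting material
14 | 4-(1,3-dioxolan-2-yl)phenol | Oc1ccc(cc1)C1OCCO1 | intermediate
15 | 2-{4-[(E)-1,2-dichloroethenyloxy]phenyl}-1,3-dioxolane | Cl/C=C(/Cl)Oc1ccc(cc1)C1OCCO1 | intermediate
16 | 2-[4-(chloroethynyloxy)phenyl]-1,3-dioxolane | ClC#COc1ccc(cc1)C1OCCO1 | intermediate
17 | lithium [4-(1,3-dioxolan-2-yl)phenoxy]ethynide | [Li]C#COc1ccc(cc1)C1OCCO1 | intermediate
18 | 2-(4-ethynyloxyphenyl)-1,3-dioxolane | C#COc1ccc(cc1)C1OCCO1 | intermediate
19 | 4-acetyl-8-[4-(1,3-dioxolan-2-yl)phenoxy]-1-(2-{2-[6-(1,3-dioxolan-2-yl)-2,3-dimethoxyphenoxy]phenyl}ethyl)-5-methoxy-2-oxabicyclo[2.2.2]octa-5,7-dien-3-one (racemic; the bridgehead configurations are tied to each other by the bicycle) | CC(=O)C12C(=O)OC(CCc3ccccc3Oc3c(C4OCCO4)ccc(OC)c3OC)(C=C1OC)C=C2Oc1ccc(cc1)C1OCCO1 | intermediate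
20 | 1-[2-[4-(1,3-dioxolan-2-yl)phenoxy]-4-(2-{2-[6-(1,3-dioxolan-2-yl)-2,3-dimethoxyphenoxy]phenyl}ethyl)-6-methoxyphenyl]ethanone | CC(=O)c1c(OC)cc(CCc2ccccc2Oc2c(C3OCCO3)ccc(OC)c2OC)cc1Oc1ccc(cc1)C1OCCO1 | intermediate
21 | 2-[4-(1,3-dioxolan-2-yl)phenoxy]-4-(2-{2-[6-(1,3-dioxolan-2-yl)-2,3-dimethoxyphenoxy]phenyl}ethyl)-6-methoxyphenyl acetate | CC(=O)Oc1c(OC)cc(CCc2ccccc2Oc2c(C3OCCO3)ccc(OC)c2OC)cc1Oc1ccc(cc1)C1OCCO1 | intermediate
22 | 2-[4-(1,3-dioxolan-2-yl)phenoxy]-4-(2-{2-[6-(1,3-dioxolan-2-yl)-2,3-dimethoxyphenoxy]phenyl}ethyl)-6-methoxyphenol | Oc1c(OC)cc(CCc2ccccc2Oc2c(C3OCCO3)ccc(OC)c2OC)cc1Oc1ccc(cc1)C1OCCO1 | intermediate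
23 | 2-{4-[5-(2-{2-[6-(1,3-dioxolan-2-yl)-2,3-dimethoxyphenoxy]phenyl}ethyl)-2,3-dimethoxyphenoxy]phenyl}-1,3-dioxolane | COc1c(OC)cc(CCc2ccccc2Oc2c(C3OCCO3)ccc(OC)c2OC)cc1Oc1ccc(cc1)C1OCCO1 | intermediate
24 | 2-(2-{2-[3-(4-formylphenoxy)-4,5-dimethoxyphenyl]ethyl}phenoxy)-3,4-dimethoxybenzaldehyde | COc1c(OC)cc(CCc2ccccc2Oc2c(C=O)ccc(OC)c2OC)cc1Oc1ccc(C=O)cc1 | intermediate
25 | tetra-O-methyl macrocyclic stilbene: 17-membered ring A–O–ring B–CH=CH–ring C–O–ring D–CH2CH2, Z alkene, methoxy groups on ring A C3 and C4 and ring C C4 and C5 | COc1cc2cc(c1OC)Oc1ccc(cc1)/C=C\c1ccc(OC)c(OC)c1Oc1ccccc1CC2 | intermediate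
26 | tetra-O-methyl ether of the target (the same macrocycle with a saturated B–C bridge) | COc1cc2cc(c1OC)Oc1ccc(cc1)CCc1ccc(OC)c(OC)c1Oc1ccccc1CC2 | intermediate
27 | CNP0114693.0: macrocyclic bis(bibenzyl) with hydroxyl groups on ring A C3 and C4 and ring C C4 and C5 | Oc1cc2cc(c1O)Oc1ccc(cc1)CCc1ccc(O)c(O)c1Oc1ccccc1CC2 | target

Total step count: 17.
Longest linear sequence: 14 steps (steps 1–7, then 11–17); steps 8–10 are a three-step branch that joins at step 11.

Steps most likely to fail

1. Step 11. The C4 methoxy donor may slow the cycloaddition so far that thermal oligomerisation of the ynol ether, or its conjugate addition at pyrone C4 with loss of methoxide, consumes the partners before ring A forms. The fallback builds the D–A bridge by olefination of a ready-made ring A. It sets out from bromide 6, which is heated with PPh3 in PhMe to give {2-[6-(1,3-dioxolan-2-yl)-2,3-dimethoxyphenoxy]benzyl}triphenylphosphonium bromide F1. Separately, commercial 3-hydroxy-4,5-dimethoxybenzaldehyde and commercial 2-(4-bromophenyl)-1,3-dioxolane are joined in an Ullmann ether synthesis (CuI, N,N-dimethylglycine, Cs2CO3, dioxane, 90 °C) to give 3-[4-(1,3-dioxolan-2-yl)phenoxy]-4,5-dimethoxybenzaldehyde F2. A Wittig reaction of the two (K2CO3, 18-crown-6, CH2Cl2, reflux) should give the stilbene 2-{4-[5-(2-{2-[6-(1,3-dioxolan-2-yl)-2,3-dimethoxyphenoxy]phenyl}ethenyl)-2,3-dimethoxyphenoxy]phenyl}-1,3-dioxolane F3 as an E/Z mixture. Hydrogenation (H2, Pd/C, EtOAc with a trace of Et3N) then comes back to the route at compound 23, before step 14.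

2. Step 10. The terminal ynol ether may oligomerise, or be hydrated to the aryl acetate, while it is quenched, filtered and concentrated. The fallback stores the alkyne as a silyl-capped surrogate. It sets out from 15, which is treated with n-BuLi as before; the lithium acetylide 17 is then trapped with i-Pr3SiCl to give {[4-(1,3-dioxolan-2-yl)phenoxy]ethynyl}triisopropylsilane F4, which can be chromatographed and kept. Desilylation with tetrabutylammonium fluoride in THF at −20 °C immediately before use comes back to the route at compound 18, which is carried as a solution into step 11.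

3. Step 15. Intermolecular carbonyl coupling may give linear and cyclic oligomers, or the reaction may stop at the pinacol stage. The fallback closes the B–C bridge by a reductive benzyl–benzyl coupling. It sets out from dialdehyde 24, which NaBH4 in MeOH–THF reduces to (4-{5-[2-(2-{6-(hydroxymethyl)-2,3-dimethoxyphenoxy}phenyl)ethyl]-2,3-dimethoxyphenoxy}phenyl)methanol F5. CBr4 and PPh3 convert this diol into the bis(bromomethyl) compound F6. Intramolecular Wurtz-type coupling (Na, tetraphenylethene, THF, rt, high dilution), a closure known for macrocyclic bis(bibenzyl)s, comes back to the route at compound 26, so that step 16 is no longer needed.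

Further compounds
F1 | step 11 | {2-[6-(1,3-dioxolan-2-yl)-2,3-dimethoxyphenoxy]benzyl}triphenylphosphonium bromide | [Br-].COc1ccc(C2OCCO2)c(Oc2ccccc2C[P+](c2ccccc2)(c2ccccc2)c2ccccc2)c1OC
F2 | step 11 | 3-[4-(1,3-dioxolan-2-yl)phenoxy]-4,5-dimethoxybenzaldehyde | O=Cc1cc(OC)c(OC)c(Oc2ccc(cc2)C2OCCO2)c1
F3 | step 11 | 2-{4-[5-(2-{2-[6-(1,3-dioxolan-2-yl)-2,3-dimethoxyphenoxy]phenyl}ethenyl)-2,3-dimethoxyphenoxy]phenyl}-1,3-dioxolane (E/Z mixture) | COc1c(OC)cc(C=Cc2ccccc2Oc2c(C3OCCO3)ccc(OC)c2OC)cc1Oc1ccc(cc1)C1OCCO1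
F4 | step 10 | {[4-(1,3-dioxolan-2-yl)phenoxy]ethynyl}triisopropylsilane | CC(C)[Si](C#COc1ccc(cc1)C1OCCO1)(C(C)C)C(C)C
F5 | step 15 | (4-{5-[2-(2-{6-(hydroxymethyl)-2,3-dimethoxyphenoxy}phenyl)ethyl]-2,3-dimethoxyphenoxy}phenyl)methanol | COc1c(OC)cc(CCc2ccccc2Oc2c(CO)ccc(OC)c2OC)cc1Oc1ccc(CO)cc1
F6 | step 15 | 1-(bromomethyl)-2-(2-{2-[3-(4-(bromomethyl)phenoxy)-4,5-dimethoxyphenyl]ethyl}phenoxy)-3,4-dimethoxybenzene | COc1c(OC)cc(CCc2ccccc2Oc2c(CBr)ccc(OC)c2OC)cc1Oc1ccc(CBr)cc1
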